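Each intermediate has two ways out, on to target with reagent or back to substrate with leaving ligand, and I follow the comparison of these two through each flask.

    reagent + intermediate → target (k1 = 35 /M/h)
    gas ⇌ reagent, rate k2*(csat - [reagent]) (k2 = 130 /h, csat = 200 mM)
    substrate ⇌ intermediate + leaving ligand (K3 = 0.10 M, k3 = 2.6 /h)

| flask | substrate | gas | time |
|---|---|---|---|
| gamma | 0.80 M | 200 mM (held) | 5.0 h |
| theta | 1.5 M | 200 mM (held) | 5.0 h |
| zeta | 3.0 M | 200 mM (held) | 5.0 h |

- at the start none of reagent is dissolved
- "hardly changes" means that all values lie within two and a half points (for a concentration: within two and a half percent of the largest)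
- run time (gamma): 5.0 h

- [target] at the end for gamma, theta, zeta, in this order
- the course of these numbers from the first flask to the last (rises all the way / hardly changes / rises, then falls / falls all the way / falls, then rises)

- **Fastest rung:** gas dissolves on a time of 0.462 min. From empty the transfer can supply 26.0 M/h, while the zeta charge starts splitting at 7.80 M/h, so supply outruns demand and I take reagent as standing at 200 mM.
- **Next rung:** reagent at that level makes the use of intermediate pseudo-first-order, with capture constant c = 7.00 /h. Substrate splits more slowly, with constant a = 2.6 /h, so I take intermediate as steady and let target follow leaving ligand, L.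
- **Last rung:** the return of intermediate to substrate runs at b·L per intermediate, with b = 26.0 /M/h, and L grows as the flask works. Return equals capture at Lc = c/b = 0.269 M, the return level.
- **What that does to the rate:** net splitting is the splitting times the share that goes on, so dL/dt = a·S/(1 + L/Lc), where S is the substrate left and C the charge, with S = C − L.
- **Integrated:** (1 + C/Lc)·ln(C/S) − L/Lc = a·t, and a·t = 13.0 at the end of the run.
- **My row:** I solve by setting L = C on the left, then putting the answer back once. This gives L of 0.785 M for gamma, 1.41 M for theta and 2.53 M for zeta. Target is L less the intermediate still standing, so I commit to a row a little below these values, and to a row that rises all the way.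
- **The forecast:** it gives 0.78 M, 1.38 M and 2.44 M, rises all the way, lower than mine for zeta, in the words “Target rises all the way, though the conversion falls”.
- **The result:** the flasks give 0.779 M, 1.38 M and 2.46 M, rises all the way. In gamma at 0.448 h intermediate falls back 1.4 times as fast as it goes on, which on the return level means L near 0.377 M, and at 5.00 h its 0.781 M of leaving ligand stands at 2.90 times Lc. In zeta at 5.00 h, 2.48 M of leaving ligand stands at 9.22 times Lc, a higher multiple than in gamma, and substrate left is 17% of the charge against 2.4% in gamma.

All constants stand for no real mixture; the rest is arithmetic.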